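Ring A (C1–C5, C10) is disconnected at C2–C3 and C1–C10. With C4 as a ketone and the benzylic C9′ as an aryl ketone, these two carbonyl carbons are 1,5-related across C5 and the methyl-bearing quaternary C10, so a single anionic double Michael annulation joins two twelve-carbon halves, closes ring A and fixes C10 relative to the carvone-derived C7 centre. The precursors are (R)-1-acetyl-2-methyl-5-isopropenylcyclohexene, used as its kinetic lithium dienolate, and 2,4,6-trimethoxyphenyl vinyl ketone. What follows is conservative: C5/C7 equilibration, stereoselective deoxygenation at C9′, two methyl additions and late unmasking of the diformylphloroglucinol.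

Key step: step 5

Numbering: eudesmane-type locants are used for all bicyclic compounds (ring A = C1–C5 and C10, ring B = C5–C10, C9′ = benzylic carbon on C1, C11 = carbinol carbon on C7); β is the face of the C10 methyl group, α the opposite face.

Remark: 14 is written as the cis-fused ring-fusion epimer expected while C7 still carries the α-isopropenyl group; C1, C5 and (from 15 on) C7 are α to carbonyl groups, so epimers at these centres converge on 16 in step 7.

Step 1
Reactants: 1 (R)-(−)-carvone
Product: 3 (5R)-2-methyl-5-(prop-1-en-2-yl)cyclohex-1-en-1-yl trifluoromethanesulfonate, via lithium enolate 2 (not isolated)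
Conditions: LiBH(s-Bu)3 (1.05 equiv), THF, −78 °C; then PhNTf2, −78 °C → rt
Reagents that add atoms: N-phenylbis(trifluoromethanesulfonimide), O=S(=O)(N(c1ccccc1)S(=O)(=O)C(F)(F)F)C(F)(F)F
Why: Conjugate (1,4-) hydride reduction of the enone by LiBH(s-Bu)3 should give regiospecifically the tetrasubstituted C1=C2 enolate 2, which is O-sulfonylated in situ (reductive enol triflation); the C5 stereocentre of carvone is not involved.

Step 2
Reactants: 3 (5R)-2-methyl-5-(prop-1-en-2-yl)cyclohex-1-en-1-yl trifluoromethanesulfonate; 4 tributyl(1-ethoxyvinyl)stannane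
Product: 6 1-[(5R)-2-methyl-5-(prop-1-en-2-yl)cyclohex-1-en-1-yl]ethan-1-one, via ethoxydiene 5 (not isolated)
Conditions: Pd(PPh3)4 (5 mol %), LiCl (3 equiv), THF, reflux; then 1 M HCl, THF, rt
Reagents that add atoms: water, O
Why: Stille coupling of the alkenyl triflate with the α-ethoxyvinyl stannane (an acetyl-anion equivalent), followed by mild acid hydrolysis of enol ether 5, should deliver the tetrasubstituted methyl enone without touching the isopropenyl group or the stereocentre.

Step 3
Reactants: 7 1,3,5-trimethoxybenzene; 8 3-chloropropanoyl chloride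
Product: 9 3-chloro-1-(2,4,6-trimethoxyphenyl)propan-1-one
Conditions: AlCl3 (1.1 equiv), CH2Cl2, −10 → 0 °C; ice–HCl quench
Reagents that add atoms: none
Why: Friedel–Crafts acylation of the very electron-rich arene should stop after one acylation because the ketone deactivates the ring, and the saturated β-chloro acid chloride avoids the polymerisation and conjugate arylation that an acryloyl electrophile invites.

Step 4
Reactants: 9 3-chloro-1-(2,4,6-trimethoxyphenyl)propan-1-one
Product: 10 1-(2,4,6-trimethoxyphenyl)prop-2-en-1-one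
Conditions: Et3N (1.5 equiv), CH2Cl2, 0 °C → rt; filtered through silica and used at once
Reagents that add atoms: none
Why: Amine-induced E1cB dehydrochlorination of the β-chloro ketone should give the aryl vinyl ketone, which is generated just before the annulation because such enones polymerise on storage.

Step 5
Reactants: 6 1-[(5R)-2-methyl-5-(prop-1-en-2-yl)cyclohex-1-en-1-yl]ethan-1-one; 10 1-(2,4,6-trimethoxyphenyl)prop-2-en-1-one
Product: 14 cis-fused diketone (4S,4aS,7R,8aR)-4a-methyl-7-(prop-1-en-2-yl)-4-(2,4,6-trimethoxybenzoyl)octahydronaphthalen-1(2H)-one, via lithium dienolate 11 (not isolated), via open-chain adduct enolate 12 (not isolated), via bicyclic lithium enolate 13 (not isolated)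
Conditions: LiN(i-Pr)2 (1.05 equiv), THF, −78 °C; 10 added slowly at −78 °C; then −78 → 0 °C; aq NH4Cl
Reagents that add atoms: none
Why: Kinetic α′-deprotonation of 6 gives the cross-conjugated dienolate 11, whose terminal methylene adds 1,4 to vinyl ketone 10 (C2–C3), and the aryl ketone enolate 12 then adds intramolecularly to the regenerated β-methyl enone at C10 (C1–C10); this is an anionic double Michael (Michael–Michael ring closure) annulation of the kind known for acetylcyclohexene dienolates with acrylates and vinyl ketones, including closures that create quaternary carbons. Ring A is closed in the 6-endo-trig mode, both former alkene carbons lying in the new ring. C10 is set kinetically by antiparallel (axial) attack on the ring B half-chair that holds the C7 isopropenyl group pseudoequatorial, which puts C1 on the isopropenyl face and the methyl group trans to it. C1 and C5 are α to carbonyl groups and should settle with the aroyl group equatorial and, while C7 is α-isopropenyl, a cis ring fusion (axial protonation of 13); both are re-equilibrated in step 7. The step needs α′- over γ-deprotonation (kinetic base at −78 °C), 1,4- over 1,2-addition (the carbonyl of 10 is shielded by two ortho-methoxy groups) and facial selectivity at C10 (secured by the carvone-derived C7 centre). The minor C10 epimer is removed by chromatography here, because once C7 is epimerisable it would converge on the enantiomer of 16.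

Step 6
Reactants: 14 cis-fused diketone (7α-isopropenyl)
Product: 15 cis-fused triketone (4S,4aS,7R,8aR)-7-acetyl-4a-methyl-4-(2,4,6-trimethoxybenzoyl)octahydronaphthalen-1(2H)-one
Conditions: OsO4 (2 mol %), NaIO4 (4 equiv), 2,6-lutidine (2 equiv), dioxane–H2O, rt
Reagents that add atoms: NaIO4 (sodium periodate; its oxygen reaches the product through OsO4), [Na+].[O-]I(=O)(=O)=O
Why: Lemieux–Johnson oxidation (catalytic dihydroxylation of the only C=C bond, then periodate cleavage of the diol) should convert the isopropenyl group into the C7 acetyl group with retention at C7, the buffered conditions leaving the ketones and the arene untouched.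

Step 7
Reactants: 15 cis-fused triketone (7α-acetyl; 5β-H)
Product: 16 trans-fused triketone (4S,4aS,7S,8aS)-7-acetyl-4a-methyl-4-(2,4,6-trimethoxybenzoyl)octahydronaphthalen-1(2H)-one (1β-aroyl; 5α-H; 7β-acetyl; 10β-methyl)
Conditions: NaOMe (0.3 equiv), MeOH, rt
Reagents that add atoms: none
Why: Reversible enolisation α to the C4 ketone and to the acetyl group should move C5 and C7 to the trans-fused isomer in which 1-aroyl and 7-acetyl are both equatorial (thermodynamic epimerisation, the trans fusion being favoured as in 5α- over 5β-6-oxo steroids), and any cis-fused remainder is separated and resubmitted.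

Step 8
Reactants: 16 trans-fused triketone
Product: 17 bis-dioxolane: 4,4-ethylenedioxy-10β-methyl-7β-(2-methyl-1,3-dioxolan-2-yl)-1β-(2,4,6-trimethoxybenzoyl)-trans-decalin (5α-H)
Conditions: (Me3SiOCH2)2 (2.5 equiv), Me3SiOTf (5 mol %), CH2Cl2, −78 → −20 °C; pyridine quench
Reagents that add atoms: 1,2-bis(trimethylsilyloxy)ethane, C[Si](C)(C)OCCO[Si](C)(C)C
Why: Noyori ketalisation should protect only the two aliphatic ketones, since the aryl ketone is shielded by two ortho-methoxy groups and a branched α-carbon, and its aprotic low-temperature conditions avoid enolisation so that C5 and C7 keep their configuration.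

Step 9
Reactants: 17 bis-dioxolane aryl ketone
Product: 18 tertiary homoallylic carbinol: 17 in which C9′ carries OH, the aryl group and a 2-methylallyl group (both C9′ epimers)
Conditions: 2-methylallylmagnesium chloride (3 equiv), THF, 0 °C; aq NH4Cl
Reagents that add atoms: 2-methylallylmagnesium chloride, CC(=C)C[Mg]Cl
Why: 2-Methylallylmagnesium chloride should add to the hindered aryl ketone through a cyclic six-membered (SE2′) transition state, without the enolisation or reduction that saturated reagents suffer, and the configuration of the new carbinol centre is irrelevant because it becomes planar in step 11.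

Step 10
Reactants: 18 tertiary homoallylic carbinol
Product: 19 tertiary carbinol with isobutyl in place of 2-methylallyl at C9′ (both C9′ epimers)
Conditions: H2 (1 atm), Pd/C (5 wt %), EtOAc, Et3N (trace), rt
Reagents that add atoms: none
Why: Heterogeneous hydrogenation of the unhindered 1,1-disubstituted alkene should give the isobutyl group, the amine-buffered neutral medium preventing ionisation or hydrogenolysis of the benzylic carbinol.

Step 11
Reactants: 19 tertiary carbinol
Product: 21 diketone: 7β-acetyl-10β-methyl-1β-[(1S)-3-methyl-1-(2,4,6-trimethoxyphenyl)butyl]-trans-decalin-4-one (5α-H), via reduced bis-dioxolane 20 (not isolated)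
Conditions: Et3SiH (3 equiv), CF3CO2H (5 equiv), CH2Cl2, −40 → 0 °C; then H2O–THF, rt
Reagents that add atoms: water, O
Why: Ionic hydrogenation: the carbinol ionises to a trimethoxybenzylic cation in which allylic A(1,3) strain with an ortho-methoxy group holds C1–H in the cation plane, so Et3SiH should deliver hydride to the face turned away from the quaternary C10 and set C9′ as S, after which aqueous CF3CO2H hydrolyses both dioxolanes.

Step 12
Reactants: 21 diketone
Product: 22 diol: 4β-hydroxy-7β-(2-hydroxypropan-2-yl)-4α,10β-dimethyl-1β-[(1S)-3-methyl-1-(2,4,6-trimethoxyphenyl)butyl]-trans-decalin (5α-H)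
Conditions: MeMgBr (5 equiv), anhydrous CeCl3 (5 equiv), THF, −78 → 0 °C; aq NH4Cl
Reagents that add atoms: methylmagnesium bromide, C[Mg]Br
Why: MeCeCl2 formed in situ is non-basic and should add to both enolisable ketones; at C4 it attacks equatorially (α-face) because the axial trajectory is blocked by the syn-axial C10 methyl group, giving the axial 4β-hydroxyl and equatorial 4α-methyl, while the acetyl group becomes the achiral dimethylcarbinol.

Step 13
Reactants: 22 diol
Product: 23 dibromide: 22 with bromine at both free aryl positions (3,5-dibromo-2,4,6-trimethoxyphenyl)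
Conditions: NBS (2.1 equiv), MeCN, 0 °C → rt, dark
Reagents that add atoms: N-bromosuccinimide, O=C1CCC(=O)N1Br
Why: Electrophilic aromatic bromination should occur only at the two remaining ring positions, each activated by two flanking methoxy groups, under neutral conditions that do not ionise the tertiary alcohols.

Step 14
Reactants: 23 dibromide
Product: 25 dialdehyde: 22 with formyl groups at both free aryl positions (2,4,6-trimethoxybenzene-1,3-dicarbaldehyde unit), via tetralithio species 24 (not isolated)
Conditions: n-BuLi (5 equiv), THF, −78 °C; DMF (8 equiv), −78 → 0 °C; aq NH4Cl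
Reagents that add atoms: N,N-dimethylformamide, CN(C)C=O
Why: After deprotonation of both hydroxyl groups, double bromine–lithium exchange should give two aryl C–Li centres each stabilised by two ortho-methoxy groups, and Bouveault formylation with DMF then installs both aldehydes under basic conditions that spare the tertiary alcohols, which Lewis-acid formylations would ionise.

Step 15
Reactants: 25 dialdehyde
Product: 26 target, 5-{(1S)-1-[(1R,4R,4aS,6S,8aR)-4-hydroxy-6-(2-hydroxypropan-2-yl)-4,8a-dimethyldecahydronaphthalen-1-yl]-3-methylbutyl}-2,4,6-trihydroxybenzene-1,3-dicarbaldehyde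
Conditions: NaSEt (10 equiv), DMF, 120 °C; then cold 1 M HCl to pH 3
Reagents that add atoms: none
Why: SN2 O-demethylation by NaSEt should remove all three methyl groups because each methoxy group is ortho or para to a formyl group and leaves as a stabilised (vinylogous carboxylate) phenoxide, the basic medium again sparing the tertiary alcohols.

Compound list
1 | (R)-(−)-carvone, (5R)-2-methyl-5-(prop-1-en-2-yl)cyclohex-2-en-1-one | CC1=CC[C@H](CC1=O)C(C)=C | starting material
2 | lithium (5R)-2-methyl-5-(prop-1-en-2-yl)cyclohex-1-en-1-olate | [Li]OC1=C(C)CC[C@H](C1)C(C)=C | intermediate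
3 | (5R)-2-methyl-5-(prop-1-en-2-yl)cyclohex-1-en-1-yl trifluoromethanesulfonate | O=S(=O)(OC1=C(C)CC[C@H](C1)C(C)=C)C(F)(F)F | intermediate
4 | tributyl(1-ethoxyvinyl)stannane | CCOC(=C)[Sn](CCCC)(CCCC)CCCC | starting material
5 | (5R)-1-(1-ethoxyvinyl)-2-methyl-5-(prop-1-en-2-yl)cyclohex-1-ene | CCOC(=C)C1=C(C)CC[C@H](C1)C(C)=C | intermediate
6 | 1-[(5R)-2-methyl-5-(prop-1-en-2-yl)cyclohex-1-en-1-yl]ethan-1-one | CC(=O)C1=C(C)CC[C@H](C1)C(C)=C | intermediate
7 | 1,3,5-trimethoxybenzene | COc1cc(OC)cc(OC)c1 | starting material
8 | 3-chloropropanoyl chloride | ClCCC(Cl)=O | starting material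
9 | 3-chloro-1-(2,4,6-trimethoxyphenyl)propan-1-one | ClCCC(=O)c1c(OC)cc(OC)cc1OC | intermediate
10 | 1-(2,4,6-trimethoxyphenyl)prop-2-en-1-one | C=CC(=O)c1c(OC)cc(OC)cc1OC | intermediate
11 | lithium 1-[(5R)-2-methyl-5-(prop-1-en-2-yl)cyclohex-1-en-1-yl]ethen-1-olate (cross-conjugated dienolate) | [Li]OC(=C)C1=C(C)CC[C@H](C1)C(C)=C | intermediate
12 | lithium enolate (aryl ketone side) of 1-[(5R)-2-methyl-5-(prop-1-en-2-yl)cyclohex-1-en-1-yl]-5-(2,4,6-trimethoxyphenyl)pentane-1,5-dione | [Li]OC(=CCCC(=O)C1=C(C)CC[C@H](C1)C(C)=C)c1c(OC)cc(OC)cc1OC | intermediate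
13 | bicyclic lithium C4–C5 enolate of 14 (1β-aroyl; 7α-isopropenyl; 10β-methyl) | O=C(c1c(OC)cc(OC)cc1OC)[C@H]1CCC(O[Li])=C2C[C@H](C(C)=C)CC[C@]12C | intermediate
14 | (4S,4aS,7R,8aR)-4a-methyl-7-(prop-1-en-2-yl)-4-(2,4,6-trimethoxybenzoyl)octahydronaphthalen-1(2H)-one (cis-fused; 1β-aroyl, 5β-H, 7α-isopropenyl, 10β-methyl) | O=C(c1c(OC)cc(OC)cc1OC)[C@H]1CCC(=O)[C@@H]2C[C@H](C(C)=C)CC[C@]12C | intermediate
15 | (4S,4aS,7R,8aR)-7-acetyl-4a-methyl-4-(2,4,6-trimethoxybenzoyl)octahydronaphthalen-1(2H)-one (cis-fused; 7α-acetyl, 5β-H) | O=C(c1c(OC)cc(OC)cc1OC)[C@H]1CCC(=O)[C@@H]2C[C@H](C(C)=O)CC[C@]12C | intermediate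
16 | (4S,4aS,7S,8aS)-7-acetyl-4a-methyl-4-(2,4,6-trimethoxybenzoyl)octahydronaphthalen-1(2H)-one (trans-fused; 1β-aroyl, 5α-H, 7β-acetyl, 10β-methyl) | O=C(c1c(OC)cc(OC)cc1OC)[C@H]1CCC(=O)[C@H]2C[C@@H](C(C)=O)CC[C@]12C | intermediate
17 | bis-dioxolane of 16: 4,4-ethylenedioxy-10β-methyl-7β-(2-methyl-1,3-dioxolan-2-yl)-1β-(2,4,6-trimethoxybenzoyl)-trans-decalin (5α-H) | O=C(c1c(OC)cc(OC)cc1OC)[C@H]1CCC3(OCCO3)[C@H]2C[C@@H](C4(C)OCCO4)CC[C@]12C | intermediate
18 | 17 with C9′ converted into C(OH)(2-methylallyl)(2,4,6-trimethoxyphenyl), both C9′ epimers | CC(=C)CC(O)(c1c(OC)cc(OC)cc1OC)[C@H]1CCC3(OCCO3)[C@H]2C[C@@H](C4(C)OCCO4)CC[C@]12C | intermediate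
19 | 17 with C9′ converted into C(OH)(isobutyl)(2,4,6-trimethoxyphenyl), both C9′ epimers | CC(C)CC(O)(c1c(OC)cc(OC)cc1OC)[C@H]1CCC3(OCCO3)[C@H]2C[C@@H](C4(C)OCCO4)CC[C@]12C | intermediate
20 | bis-dioxolane with (9′S)-CH(isobutyl)(2,4,6-trimethoxyphenyl) at C1β: 4,4-ethylenedioxy-10β-methyl-7β-(2-methyl-1,3-dioxolan-2-yl)-1β-[(1S)-3-methyl-1-(2,4,6-trimethoxyphenyl)butyl]-trans-decalin | CC(C)C[C@H](c1c(OC)cc(OC)cc1OC)[C@H]1CCC3(OCCO3)[C@H]2C[C@@H](C4(C)OCCO4)CC[C@]12C | intermediate
21 | 7β-acetyl-10β-methyl-1β-[(1S)-3-methyl-1-(2,4,6-trimethoxyphenyl)butyl]-trans-decalin-4-one (5α-H) | CC(C)C[C@H](c1c(OC)cc(OC)cc1OC)[C@H]1CCC(=O)[C@H]2C[C@@H](C(C)=O)CC[C@]12C | intermediate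
22 | 4β-hydroxy-7β-(2-hydroxypropan-2-yl)-4α,10β-dimethyl-1β-[(1S)-3-methyl-1-(2,4,6-trimethoxyphenyl)butyl]-trans-decalin (5α-H) | CC(C)C[C@H](c1c(OC)cc(OC)cc1OC)[C@H]1CC[C@@](C)(O)[C@H]2C[C@@H](C(C)(C)O)CC[C@]12C | intermediate
23 | 22 with a 3,5-dibromo-2,4,6-trimethoxyphenyl group | CC(C)C[C@H](c1c(OC)c(Br)c(OC)c(Br)c1OC)[C@H]1CC[C@@](C)(O)[C@H]2C[C@@H](C(C)(C)O)CC[C@]12C | intermediate
24 | dilithium dialkoxide of 23 with both C–Br replaced by C–Li | CC(C)C[C@H](c1c(OC)c([Li])c(OC)c([Li])c1OC)[C@H]1CC[C@@](C)(O[Li])[C@H]2C[C@@H](C(C)(C)O[Li])CC[C@]12C | intermediate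
25 | 22 with a 3,5-diformyl-2,4,6-trimethoxyphenyl group | CC(C)C[C@H](c1c(OC)c(C=O)c(OC)c(C=O)c1OC)[C@H]1CC[C@@](C)(O)[C@H]2C[C@@H](C(C)(C)O)CC[C@]12C | intermediate
26 | 5-{(1S)-1-[(1R,4R,4aS,6S,8aR)-4-hydroxy-6-(2-hydroxypropan-2-yl)-4,8a-dimethyldecahydronaphthalen-1-yl]-3-methylbutyl}-2,4,6-trihydroxybenzene-1,3-dicarbaldehyde (CNP0409870.4) | CC(C)C[C@H](c1c(O)c(C=O)c(O)c(C=O)c1O)[C@H]1CC[C@@](C)(O)[C@H]2C[C@@H](C(C)(C)O)CC[C@]12C | target

Total step count: 15
Longest linear sequence: 13 steps (steps 1, 2 and 5–15 from (R)-carvone; the arm from 1,3,5-trimethoxybenzene, steps 3–15, is equally long)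

Steps most likely to fail

1. Step 5. The ring-closing conjugate addition at the fully substituted C10 may be slower than proton transfer within enolate 12 and than oligomerisation of vinyl ketone 10, and attack may not discriminate well between the two faces of ring B. The fallback replaces the anionic ring closure by a Lewis-acid-mediated one. Starting again from 6 and 10, only the first Michael addition is run at −78 °C and enolate 12 is trapped with Me3SiCl to give the regiodefined trimethylsilyl enol ether F1, which is isolated. TiCl4 (CH2Cl2, −78 °C) then activates the enone for an intramolecular Mukaiyama–Michael addition that forms C1–C10, and aqueous work-up comes back to the route at 14.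

2. Step 11. Hydride transfer to the planar benzylic cation may take place mainly on the face syn to C10 and give the C9′ epimer, and the dioxolanes may be opened reductively if ionisation of the carbinol is slow.

3. Step 14. The second bromine–lithium exchange on an already polyanionic substrate may be incomplete, or an aryl C–Li centre may be protonated, so that monoformylated material results. The fallback uses catalytic C–C coupling and oxidative cleavage in place of organolithium chemistry. From 23, double Stille coupling with tributyl(vinyl)stannane (Pd2(dba)3, P(t-Bu)3, CsF, dioxane, 100 °C) gives the 3,5-divinylarene F2, and Lemieux–Johnson cleavage of both vinyl groups (OsO4 cat., NaIO4, 2,6-lutidine, dioxane–H2O) comes back to the route at 25.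

Further compounds
F1 | step 5 | trimethylsilyl enol ether (aryl ketone side) of 1-[(5R)-2-methyl-5-(prop-1-en-2-yl)cyclohex-1-en-1-yl]-5-(2,4,6-trimethoxyphenyl)pentane-1,5-dione | C[Si](C)(C)OC(=CCCC(=O)C1=C(C)CC[C@H](C1)C(C)=C)c1c(OC)cc(OC)cc1OC
F2 | step 14 | 22 with a 2,4,6-trimethoxy-3,5-divinylphenyl group | CC(C)C[C@H](c1c(OC)c(C=C)c(OC)c(C=C)c1OC)[C@H]1CC[C@@](C)(O)[C@H]2C[C@@H](C(C)(C)O)CC[C@]12C
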